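## Retrosynthetic overview
1. The target is a linear trimer of 8-methoxynaphthalen-1-ol: unit A (C2) – unit B (C2', C4') – unit C (C4''). The last step removes three MOM ethers.
2. The B–C bond (C4'–C4'') comes from a Negishi coupling of an A–B bromide with the C4-zinc reagent made from the 4-bromo MOM ether.
3. The A–B bond (C2–C2') comes from an iodide-selective Negishi coupling of the 4-bromo-2-iodo MOM ether (unit B) with the C2-zinc reagent made by directed ortho-metalation of the plain MOM ether (unit A).
4. Both halides are placed by OH-directed halogenation of the free naphthol: NBS para first, then NIS ortho.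
5. No ring is formed, since all three naphthalenes are bought intact. The bond order is A–B first, B–C second.

Assumption: the SMILES has no stereodescriptor and no stereocentre, and both biaryl axes (2,2' with only two ortho OH, 4,4' with only peri H) rotate at or near room temperature, so no configuration has to be set.

## Route

Step 1
Reactants: 1 8-methoxynaphthalen-1-ol
Product: 2 4-bromo-8-methoxynaphthalen-1-ol
Conditions: NBS (1.0 equiv), MeCN, −10 to 0 °C, dark
Reagents that add atoms: N-bromosuccinimide, O=C1CCC(=O)N1Br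
Why: In this electrophilic aromatic bromination the free-naphthol ring is the most electron-rich, NBS in polar MeCN attacks para to OH (C4), and the peri O–H···OMe hydrogen bond suppresses ortho delivery; no stereo element is formed.

Step 2
Reactants: 2 4-bromo-8-methoxynaphthalen-1-ol
Product: 3 1-bromo-5-methoxy-4-(methoxymethoxy)naphthalene
Conditions: NaH (1.2 equiv), MOMCl (1.3 equiv), DMF, 0 °C to rt
Reagents that add atoms: chloromethyl methyl ether (MOMCl), COCCl
Why: This is a Williamson-type O-alkylation of the sodium naphtholate, and the resulting acetal tolerates organolithium, zinc and palladium chemistry.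

Step 3
Reactants: 2 4-bromo-8-methoxynaphthalen-1-ol
Product: 4 4-bromo-2-iodo-8-methoxynaphthalen-1-ol
Conditions: NIS (1.05 equiv), TFA (10 mol %), dry MeCN, 0 °C, dark
Reagents that add atoms: N-iodosuccinimide, O=C1CCC(=O)N1I
Why: In this electrophilic aromatic iodination C4 is blocked, so C2 is the only OH-activated position left on the phenolic ring.

Step 4
Reactants: 4 4-bromo-2-iodo-8-methoxynaphthalen-1-ol
Product: 5 4-bromo-2-iodo-8-methoxy-1-(methoxymethoxy)naphthalene
Conditions: NaH (1.2 equiv), MOMCl (1.4 equiv), DMF, 0 °C to rt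
Reagents that add atoms: chloromethyl methyl ether (MOMCl), COCCl
Why: This is a Williamson-type O-alkylation in which full deprotonation with NaH overcomes the flanked, hydrogen-bonded OH, and both aryl halides are inert.

Step 5
Reactants: 1 8-methoxynaphthalen-1-ol
Product: 6 1-methoxy-8-(methoxymethoxy)naphthalene
Conditions: NaH (1.2 equiv), MOMCl (1.3 equiv), DMF, 0 °C to rt
Reagents that add atoms: chloromethyl methyl ether (MOMCl), COCCl
Why: This Williamson-type O-alkylation installs both the protecting group and the directing group for the next step.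

Step 6
Reactants: 6 1-methoxy-8-(methoxymethoxy)naphthalene (1.3 equiv); 5 4-bromo-2-iodo-8-methoxy-1-(methoxymethoxy)naphthalene (1.0 equiv)
Product: 9 4-bromo-8,8'-dimethoxy-1,1'-bis(methoxymethoxy)-2,2'-binaphthalene, via C2-aryllithium 7 (not isolated), via C2-arylzinc chloride 8 (not isolated)
Conditions: 6, n-BuLi (1.25 equiv), TMEDA, THF, 0 °C, 1.5 h; ZnCl2 (1.4 equiv, THF), 0 °C to rt; then 5, Pd(PPh3)4 (5 mol %), THF, rt to 40 °C
Reagents that add atoms: n-BuLi, [Li]CCCC (gives the Li of 7); ZnCl2, Cl[Zn]Cl (gives the Zn and Cl of 8); nothing from either remains in 9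
Why: Directed ortho-metalation (OMOM outranks OMe, so C2 rather than C7 is lithiated), Li-to-Zn transmetalation and Negishi cross-coupling, in which zerovalent palladium inserts into C–I of 5 much faster than into C–Br, form a freely rotating 2,2' axis with nothing stereochemical to control.

Step 7
Reactants: 3 1-bromo-5-methoxy-4-(methoxymethoxy)naphthalene (1.5 equiv); 9 4-bromo-8,8'-dimethoxy-1,1'-bis(methoxymethoxy)-2,2'-binaphthalene (1.0 equiv)
Product: 12 8,8'-dimethoxy-4-[5-methoxy-4-(methoxymethoxy)naphthalen-1-yl]-1,1'-bis(methoxymethoxy)-2,2'-binaphthalene, via C4-aryllithium 10 (not isolated), via C4-arylzinc chloride 11 (not isolated)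
Conditions: 3, n-BuLi (1.5 equiv), THF, −78 °C, 20 min; ZnCl2 (1.6 equiv, THF), −78 °C to rt; then 9, Pd2(dba)3 (2 mol %), RuPhos (8 mol %), THF, 65 °C
Reagents that add atoms: n-BuLi, [Li]CCCC (gives the Li of 10); ZnCl2, Cl[Zn]Cl (gives the Zn and Cl of 11); nothing from either remains in 12
Why: Bromine–lithium exchange (much faster at −78 °C than ortho-deprotonation), transmetalation and a Negishi cross-coupling with a bulky biarylphosphine built for hindered, electron-rich bromides form a 1,1'-binaphthyl-type axis that has no ortho substituents and is not configurationally fixed.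

Step 8
Reactants: 12 8,8'-dimethoxy-4-[5-methoxy-4-(methoxymethoxy)naphthalen-1-yl]-1,1'-bis(methoxymethoxy)-2,2'-binaphthalene
Product: 13 4-(4-hydroxy-5-methoxynaphthalen-1-yl)-8,8'-dimethoxy-[2,2'-binaphthalene]-1,1'-diol (target)
Conditions: HCl (1.25 M in MeOH), THF, 40 °C, degassed, argon
Reagents that add atoms: none
Why: Acid-catalysed transacetalisation cleaves all three MOM acetals, the large excess of MeOH traps the oxocarbenium ion before it can attack the electron-rich rings, the aryl methyl ethers are untouched, and argon protects the oxidisable naphthols.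

## Compound list
1 | 8-methoxynaphthalen-1-ol | COc1cccc2cccc(O)c12 | starting material
2 | 4-bromo-8-methoxynaphthalen-1-ol | COc1cccc2c(Br)ccc(O)c12 | intermediate
3 | 1-bromo-5-methoxy-4-(methoxymethoxy)naphthalene | COCOc1ccc(Br)c2cccc(OC)c12 | intermediate
4 | 4-bromo-2-iodo-8-methoxynaphthalen-1-ol | Ic1cc(Br)c2cccc(OC)c2c1O | intermediate
5 | 4-bromo-2-iodo-8-methoxy-1-(methoxymethoxy)naphthalene | Ic1cc(Br)c2cccc(OC)c2c1OCOC | intermediate
6 | 1-methoxy-8-(methoxymethoxy)naphthalene | COCOc1cccc2cccc(OC)c12 | intermediate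
7 | [8-methoxy-1-(methoxymethoxy)naphthalen-2-yl]lithium | [Li]c1ccc2cccc(OC)c2c1OCOC | intermediate (not isolated)
8 | [8-methoxy-1-(methoxymethoxy)naphthalen-2-yl]zinc chloride | Cl[Zn]c1ccc2cccc(OC)c2c1OCOC | intermediate (not isolated)
9 | 4-bromo-8,8'-dimethoxy-1,1'-bis(methoxymethoxy)-2,2'-binaphthalene | COCOc1c(-c2cc(Br)c3cccc(OC)c3c2OCOC)ccc2cccc(OC)c12 | intermediate
10 | [5-methoxy-4-(methoxymethoxy)naphthalen-1-yl]lithium | [Li]c1ccc(OCOC)c2c(OC)cccc12 | intermediate (not isolated)
11 | [5-methoxy-4-(methoxymethoxy)naphthalen-1-yl]zinc chloride | Cl[Zn]c1ccc(OCOC)c2c(OC)cccc12 | intermediate (not isolated)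
12 | 8,8'-dimethoxy-4-[5-methoxy-4-(methoxymethoxy)naphthalen-1-yl]-1,1'-bis(methoxymethoxy)-2,2'-binaphthalene | COCOc1c(-c2cc(-c3ccc(OCOC)c4c(OC)cccc34)c3cccc(OC)c3c2OCOC)ccc2cccc(OC)c12 | intermediate
13 | 4-(4-hydroxy-5-methoxynaphthalen-1-yl)-8,8'-dimethoxy-[2,2'-binaphthalene]-1,1'-diol (CNP0542019.0) | COc1cccc2ccc(-c3cc(-c4ccc(O)c5c(OC)cccc45)c4cccc(OC)c4c3O)c(O)c12 | target

Total step count: 8
Longest linear sequence: 6 steps (1 → 2 → 4 → 5 → 9 → 12 → 13)

## Three steps most likely to fail

**Step 1.** The risks are bromination at C2 or C5 instead of C4, and over-bromination. The fallback sets out from 1 and comes back at 3 and at 5, by-passing 2 and 4. Both activated positions are brominated on purpose (NBS 2.1 equiv, MeCN) to give 2,4-dibromo-8-methoxynaphthalen-1-ol F1. This is protected (NaH, MOMCl, DMF) as 2,4-dibromo-8-methoxy-1-(methoxymethoxy)naphthalene F2. A chelation-controlled bromine–magnesium exchange with iPrMgCl·LiCl (THF, −15 °C) then takes only the bromine next to OMOM and gives [4-bromo-8-methoxy-1-(methoxymethoxy)naphthalen-2-yl]magnesium chloride F3. A water quench of this reagent gives 3, and an I2 quench gives 5.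

**Step 6.** The risks are partial lithiation at C7 next to OMe and erosion of the iodide-over-bromide selectivity. The fallback sets out from 1 and comes back at 7. The metal position is fixed by a halogen rather than by competing directing groups. Amine-mediated ortho-bromination of 1 (NBS, iPr2NH 10 mol %, CH2Cl2, 0 °C) gives 2-bromo-8-methoxynaphthalen-1-ol F4. NaH and MOMCl convert it into 2-bromo-8-methoxy-1-(methoxymethoxy)naphthalene F5. Bromine–lithium exchange (n-BuLi, THF, −78 °C) then delivers aryllithium 7 regiospecifically, and this is zincated and coupled as before.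

**Step 7.** The risk is that the hindered, electron-rich bromide 9 couples slowly and the zinc reagent is lost to protonation. The fallback sets out from 9 and comes back at 12 by reversing the polarity of the B–C bond. Miyaura borylation of 9 (B2pin2, Pd(dppf)Cl2, KOAc, dioxane, 90 °C) gives 2-[8,8'-dimethoxy-1,1'-bis(methoxymethoxy)-[2,2'-binaphthalen]-4-yl]-4,4,5,5-tetramethyl-1,3,2-dioxaborolane F6. This isolable nucleophile is joined to the small bromide 3 by Suzuki–Miyaura coupling (Pd(OAc)2, SPhos, K3PO4, toluene/H2O, 90 °C) to give 12.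

## Further compounds
F1 | step 1 | 2,4-dibromo-8-methoxynaphthalen-1-ol | COc1cccc2c(Br)cc(Br)c(O)c12
F2 | step 1 | 2,4-dibromo-8-methoxy-1-(methoxymethoxy)naphthalene | COCOc1c(Br)cc(Br)c2cccc(OC)c12
F3 | step 1 | [4-bromo-8-methoxy-1-(methoxymethoxy)naphthalen-2-yl]magnesium chloride | COCOc1c([Mg]Cl)cc(Br)c2cccc(OC)c12
F4 | step 6 | 2-bromo-8-methoxynaphthalen-1-ol | COc1cccc2ccc(Br)c(O)c12
F5 | step 6 | 2-bromo-8-methoxy-1-(methoxymethoxy)naphthalene | COCOc1c(Br)ccc2cccc(OC)c12
F6 | step 7 | 2-[8,8'-dimethoxy-1,1'-bis(methoxymethoxy)-[2,2'-binaphthalen]-4-yl]-4,4,5,5-tetramethyl-1,3,2-dioxaborolane | COCOc1c(-c2cc(B3OC(C)(C)C(C)(C)O3)c3cccc(OC)c3c2OCOC)ccc2cccc(OC)c12
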